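A spent carrier charged at 0.0250 mM could not move 0.5 mM of starting material in one trip, so it had to turn over many times, and I asked what each turn costs in quench.

common to all: starting material 5.0 × 10⁻⁴ M; salt in the second phase 1.20 equiv; spent carrier 5 mol%; time 20 s; volume of the second phase over the first 0.50
- delta: protic impurity 0.200 mM
- alpha: protic impurity 0.300 mM
- theta: protic impurity 0.500 mM

    starting material + fresh carrier → product + spent carrier (k1 = 50000 /M/s)
    spent carrier + salt in the second phase ⇌ fresh carrier + spent salt in the second phase (K2 = 1.3, k2 = 2200 /M/s)
    starting material + protic impurity → quenched substrate (k3 = 140 /M/s)

1. amount of product at the end, in percent of the starting material charged for delta, alpha, theta, in this order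
2. the shape of the row from first to last (rises all the way / falls all the way / rises, then falls / hardly changes / falls, then rises)

- in the second phase: salt in the second phase, spent salt in the second phase; everything else is in the first
- charges count per volume of the first phase; a concentration in a rate is the amount of a species over the volume of its own phase; every rate counts per litre of the first phase
- "hardly changes" means that all values lie within two and a half points (for a concentration: within two and a half percent of the largest)
- run time (delta): 20 s

I began with delta. As charged, the half-life of fresh carrier by step 1 alone was 0.028 s, and that of spent carrier by the forward direction of step 2 alone was 0.26 s, so at the start I took spent carrier as the resting state and its loading as the rate-limiting step. That holds while the first-order constant of use, 25.0 /s, exceeds that of loading, 2.64 /s. With the salt as charged, the crossing lay near 0.0528 mM of starting material.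

Above it, I reckoned product to form at a ceiling equal to the forward loading rate, using the salt's 1.20 mM in its own phase:

ceiling = 0.0660 mM/s, quench at the start = 0.0140 mM/s

So I reckoned the quench at 17.5% of the traffic at the start. With the ceiling held constant and x the quench over the ceiling, integrating to empty gave:

product share = ln(1 + x)/x = 90.7%

I committed to that number, then saw its weak link. Each product uses one salt, so at that yield about a quarter of the salt would remain, and the ceiling falls with it. I reforged the ratio of the two rates, with [salt] counted per volume of the first phase:

quench rate / product rate = m [starting material]/[salt]

Here m, the selectivity factor of the flask, is the quench constant times [protic impurity] times the volume ratio, over the loading constant times the carrier charge. Holding [protic impurity] at its charge and dropping the way back, this integrates to: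

salt left at the end, as a share of its charge = (1 − (1 − m)/equivalents)^(1/(1 − m))

delta: m = 0.255, salt left 27.2%, product 87.4%

alpha: m = 0.382, salt left 31.0%, product 82.8%

theta: m = 0.636, salt left 37.1%, product 75.5%

At the falling ceiling, my reckoning gave delta 11.8 s to bring its salt down that far, less than the 20 s allowed.

The forecast gave 86%, 81.5% and 74%, lower than mine at the far end, with a row that falls all the way, and said “Product falls steadily as impurity rises.”

The flasks gave 86.0%, 81.6% and 73.7%, so the row falls all the way, each a little under my figure. In delta at 20.0 s, 27.1% of the salt remained, against my 27.2%. Carried to theta, m = 0.636 gave salt left at 37.1%, and theta held 36.8% of its salt at 20.0 s.

The constants used here are those of an exercise; the rest is arithmetic.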